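The readings come from a simulation with made-up constants.

No flask can hold more D than the J charged, and if each D costs one G, none can hold more than its G allows. The north-east run's G allowed 82.5% of its J, yet I saw it crawling at 47.6% after 8.00 h.

| flask | J | G | temperature | remark | time |
|---|---|---|---|---|---|
| east | 0.40 M | 0.22 M | −10 °C | run made earlier |  |
| north-east | 0.40 M | 0.33 M | 30 °C | run made earlier |  |
| south-east | 0.80 M | 0.44 M | −10 °C | run made earlier |  |
| grey | 0.40 M | 0.440 M | −5 °C |  | 12 h |
| red | 0.40 M | 0.440 M | 45 °C |  | 12 h |
| teal | 0.40 M | 0.440 M | 5 °C |  | 12 h |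
| blue | 0.40 M | 0.440 M | 65 °C |  | 12 h |
| green | 0.40 M | 0.440 M | 25 °C |  | 12 h |

| run | time / h | D / % |
|---|---|---|
| east | 5.00 | 0 |
| east | 15.0 | 1.2 |
| east | 30.0 | 2.9 |
| east | 50.0 | 6.3 |
| north-east | 0.500 | 7.7 |
| north-east | 1.33 | 20.1 |
| north-east | 3.00 | 35.1 |
| north-east | 8.00 | 47.6 |
| south-east | 12.0 | 1.2 |
| south-east | 25.0 | 2.4 |
| south-east | 30.0 | 3.9 |
| south-east | 50.0 | 7.0 |

(readings scatter by 0.5 percentage points)

1. the flasks by amount of D, in percent of the J charged, highest first, at 12 h (grey / red / teal / blue / green)
2. the amount of D, in percent of the J charged of the flask you put first, at 12 h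
3. the amount of D, in percent of the J charged of the flask you put last, at 12 h

- what was read earlier has a scatter of 0.5 percentage points, one standard deviation
- a reading or a percentage of D counts all its forms, free or not

So I supposed that J was also being lost by a path taking a second J, a loss that grows with the J present. North-east gave 2.75 M⁻¹ for a quantity I called λ, the waste coefficient: J lost per J turned into D, divided by the J charged, [J]₀. The share of J finishing as D is then 1/(1 + λ[J]₀).

Two versions of the five flasks could be solved in the head. With λ at zero, G stands at 1.10 equivalents, J is the limiting reagent, and the ceiling is 100%. With λ at its north-east value at every temperature, a finished flask reaches 47.6%.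

These were marks rather than bounds: the second rested on one run at one temperature, so a colder flask could finish under it, and heat would say where each flask stood. East showed 0% at 5.00 h and then a rising slope, while north-east already had 7.7% at 0.500 h, so something stands between J and D and leaves faster when hot. I bet that this lone exit climbs more steeply with temperature than capture by J does, which puts blue nearest the ceiling, then red, then green. Teal and grey were a matter of the clock: east had 1.2% at 15.0 h, so I put grey last, under 6.3%.

The forecast gave green > red > blue > teal > grey, with 63% (52% to 74%) first and 5.5% (3.5% to 8%) last, and it leaned the other way from me: “If activator loss has the higher barrier, the plateau falls when hot”.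

The flasks gave blue > red > green > teal > grey, with blue at 81.2% and grey at 3.66%.

    J + G → Q (k = 1.20 M⁻¹ h⁻¹, Ea = 60.0 kJ mol⁻¹)
    Q → D (k = 0.990 h⁻¹, Ea = 82.0 kJ mol⁻¹)
    J + Q → Z (k = 2.00 M⁻¹ h⁻¹, Ea = 59.0 kJ mol⁻¹)
    G + D ⇌ L, settled at all times (K = 5.00 M⁻¹, ΔH = −4.00 kJ mol⁻¹)
    X ⇌ D, rate k5*(cs5 - [D]) while solid is left; crystals form when [D] > cs5 (solubility = 0.290 M, k = 43.0 h⁻¹)
    (constants at 25 °C)

The fork is Q → D against J + Q → Z. In blue, Z held the other 18.8% of the J at 12.0 h, so blue's coefficient was 0.578 M⁻¹, less than the 2.75 M⁻¹ from north-east. The neighbouring flask is blue with 0.10 M of J, which makes G 4.40 equiv. Blue's coefficient then gives 94.5% as D. In that neighbouring flask, Z came to 5.41% and D to 94.6%.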